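Everything rests on opening the phloroglucinol A ring at its C1'–C2' bond. This unfolds ring A into a linear 3,5,7-triketo ester in which the oxygenated carbons C2', C4' and C6' are the chain carbonyls C1, C3 and C5, C1' is the methylene C6 and the aryl ketone is C7: the 1,3,5-oxygen pattern of ring A with its acyl group on C1' is the feature exploited. One base-mediated Claisen closure (C6 onto ester C1) then forms the six-membered carbocycle, which aromatises to the finished acylphloroglucinol. The precursor is methyl 9-aryl-3,5,7-trioxononanoate bearing the unprotected 4-hydroxy-3,5-diprenylphenyl group, so the saturated linker and both prenyl groups are in place beforehand.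

Key step: step 3

Remark: the target has no stereocentre and no stereogenic double bond (each alkene ends in two methyl groups), so there is no enantiomer or configuration to control.
Remark: phenoxides and enolates formed by simple deprotonation are treated as ionised forms of the numbered compounds and carry no number of their own.
Remark: methyl 3,5-dioxohexanoate (5) is taken as purchasable; otherwise it is one step from dehydroacetic acid by magnesium methoxide methanolysis.
Remark: the B-ring phenol is carried unprotected, because every step after the prenylation runs in base, where the phenoxide protects itself, and no deprotection then has to be done next to the acid-sensitive prenyl groups.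

Step 1
Reactants: 1 methyl 3-(4-hydroxyphenyl)propanoate (methyl phloretate); 2 prenyl bromide (1-bromo-3-methylbut-2-ene)
Product: 4 methyl 3-[4-hydroxy-3,5-bis(3-methylbut-2-enyl)phenyl]propanoate, via monoprenyl ester 3 (not isolated)
Conditions: NaH (1.1 equiv), toluene, 0 °C → rt, then 2 (1.1 equiv), rt; second portion of NaH and 2 (1.1 equiv each), rt; aq. NH4Cl
Reagents that add atoms: prenyl bromide (2), CC(C)=CCBr
Why: ortho C-allylation of a sodium phenoxide held as a tight ion pair in non-polar toluene, where the sodium-bound oxygen is shielded and the allylic bromide is delivered to the neighbouring ring carbon; the dienone re-aromatises and, with the para position blocked, a second deprotonation and alkylation fills the other ortho position, as is known for para-substituted phenols.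

Step 2
Reactants: 4 methyl 3-[4-hydroxy-3,5-bis(3-methylbut-2-enyl)phenyl]propanoate; 5 methyl 3,5-dioxohexanoate
Product: 6 methyl 9-[4-hydroxy-3,5-bis(3-methylbut-2-enyl)phenyl]-3,5,7-trioxononanoate
Conditions: 5 (2.5 equiv), LDA (7.5 equiv), THF, 0 °C; then 4 pre-treated with LDA (1.0 equiv, THF, −78 °C), −78 → 0 °C; cold 1 M HCl to pH 4; short silica plug, used at once
Reagents that add atoms: methyl 3,5-dioxohexanoate (5), COC(=O)CC(=O)CC(C)=O
Why: Claisen-type acylation of a 1,3,5-tricarbonyl polyanion at its terminal carbon: in the trilithio derivative of 5 the C6 carbanion is the last formed and least stabilised, so it alone attacks the ester of 4, while the excess trianion absorbs proton transfer from the more acidic product and the phenol travels as its inert lithium phenoxide.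

Step 3
Reactants: 6 methyl 9-[4-hydroxy-3,5-bis(3-methylbut-2-enyl)phenyl]-3,5,7-trioxononanoate
Product: 8 3-[4-hydroxy-3,5-bis(3-methylbut-2-enyl)phenyl]-1-(2,4,6-trihydroxyphenyl)propan-1-one (the target), via 2-acylcyclohexane-1,3,5-trione 7 (not isolated)
Conditions: Mg(OMe)2 (6 equiv), degassed MeOH, Ar, rt → 60 °C; then 1 M HCl to pH 3 at 0 °C, EtOAc
Reagents that add atoms: none
Why: Magnesium methoxide converts 6 into its chelated polyenolate, in which C6, the carbon between the C5 and C7 carbonyls, adds to the ester carbon C1, the one carbonyl not tied up as an enolate, and the tetrahedral adduct expels methoxide to give trione 7, which enolises three times to the aromatic 2,4,6-trihydroxyphenyl ketone. This is an intramolecular Claisen (Dieckmann-type) condensation, the known base-mediated cyclisation of 3,5,7-trioxoalkanoate esters to acylphloroglucinols. The one ring formed, the six-membered carbocyclic A ring made of chain carbons C1 to C6, closes in the 6-exo-trig mode at the ester carbonyl and creates the C6–C1 bond that becomes C1'–C2'. No stereocentre is formed, since the sp3 ring carbons of 7 vanish on aromatisation. The step needs Claisen closure to beat the two aldol modes (C2 onto C7, leading to a 6-aralkyl resorcylate; C8 onto C3, leading to a 3,5-dihydroxyphenylacetate) and lactonisation to a 2-pyranone; the methyl ester terminus, the water-free methoxide medium that cannot saponify it, and the excess base with magnesium chelation that keeps the ketones enolised and so unreactive as electrophiles secure this. Aromatisation to the phloroglucinolate makes the closure irreversible, and cold, brief acidification releases 8 without cyclising the ortho-prenylphenol to a chroman.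

Compound list
1 | methyl 3-(4-hydroxyphenyl)propanoate (methyl phloretate) | COC(=O)CCc1ccc(O)cc1 | starting material
2 | prenyl bromide (1-bromo-3-methylbut-2-ene) | CC(C)=CCBr | starting material
3 | methyl 3-[4-hydroxy-3-(3-methylbut-2-enyl)phenyl]propanoate (monoprenyl ester) | COC(=O)CCc1ccc(O)c(CC=C(C)C)c1 | intermediate
4 | methyl 3-[4-hydroxy-3,5-bis(3-methylbut-2-enyl)phenyl]propanoate | COC(=O)CCc1cc(CC=C(C)C)c(O)c(CC=C(C)C)c1 | intermediate
5 | methyl 3,5-dioxohexanoate | COC(=O)CC(=O)CC(C)=O | starting material
6 | methyl 9-[4-hydroxy-3,5-bis(3-methylbut-2-enyl)phenyl]-3,5,7-trioxononanoate | COC(=O)CC(=O)CC(=O)CC(=O)CCc1cc(CC=C(C)C)c(O)c(CC=C(C)C)c1 | intermediate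
7 | 2-{3-[4-hydroxy-3,5-bis(3-methylbut-2-enyl)phenyl]propanoyl}cyclohexane-1,3,5-trione | O=C1CC(=O)CC(=O)C1C(=O)CCc1cc(CC=C(C)C)c(O)c(CC=C(C)C)c1 | intermediate
8 | 4,2',4',6'-tetrahydroxy-3,5-diprenyldihydrochalcone; 3-[4-hydroxy-3,5-bis(3-methylbut-2-enyl)phenyl]-1-(2,4,6-trihydroxyphenyl)propan-1-one | CC(C)=CCc1cc(CCC(=O)c2c(O)cc(O)cc2O)cc(CC=C(C)C)c1O | target

Total step count: 3. Longest linear sequence: 3 steps (1 → 4 → 6 → 8).

Steps most likely to fail

Step 3. The chain may close through one of the aldol modes or lactonise instead of undergoing Claisen closure, or the ester may be cleaved by adventitious hydroxide so that Claisen closure is no longer possible. The fallback makes the aryl–acyl bond on a ready-made phloroglucinol ring; it sets out from 4 and comes back to the route at 8. Ester 4 would be converted with MeNHOMe·HCl and i-PrMgCl (THF, −20 °C) into the Weinreb amide N-methoxy-N-methyl-3-[4-hydroxy-3,5-bis(3-methylbut-2-enyl)phenyl]propanamide F1. Phloroglucinol would be etherified (MOMCl, i-Pr2NEt, CH2Cl2) to 1,3,5-tris(methoxymethoxy)benzene F2, and lithiation between two acetal oxygens (n-BuLi, THF, 0 °C) would give 2,4,6-tris(methoxymethoxy)phenyllithium F3. Addition of F3 to the lithium phenoxide of F1 should give 3-[4-hydroxy-3,5-bis(3-methylbut-2-enyl)phenyl]-1-[2,4,6-tris(methoxymethoxy)phenyl]propan-1-one F4. Brief treatment with dilute HCl in MeOH at rt, stopped as soon as the last acetal is gone, should then give 8. This costs an acid step next to the prenyl groups, which is why it is the fallback and not the route.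

Step 2. Proton transfer from the enolisable ester or from the acidic product to the trianion may stall the acylation, and the open-chain triketo ester may cyclise or lactonise during acidic work-up and purification. The fallback carries the chain as a stable lactone; it sets out from 4 and comes back to the route at 6, which is formed in the flask and goes on to 8. The lithium phenoxide of 4 would acylate the 6-methyl carbanion of the dianion of 4-hydroxy-6-methylpyran-2-one (triacetic acid lactone, LDA 2.2 equiv, THF, −78 → 0 °C) to give 4-hydroxy-6-{4-[4-hydroxy-3,5-bis(3-methylbut-2-enyl)phenyl]-2-oxobutyl}pyran-2-one F5, a storable solid. Magnesium methoxide in refluxing methanol should open the lactone by methanolysis to 6, which would cyclise under the conditions of step 3 without isolation.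

Step 1. O-alkylation, incomplete second alkylation and over-alkylation to dienones may erode regiocontrol and material throughput. The fallback fixes the positions with halogens and brings in the prenyl groups by cross-coupling; it sets out from 1 and comes back to the route at 4. Iodination of 1 (NIS 2.1 equiv, cat. TsOH, MeCN, rt) should give methyl 3-(4-hydroxy-3,5-diiodophenyl)propanoate F6, and acetylation (Ac2O, pyridine) should give methyl 3-(4-acetoxy-3,5-diiodophenyl)propanoate F7. Double Stille coupling with tributyl(3-methylbut-2-enyl)stannane (Pd(PPh3)4, DMF, 90 °C), which is expected to bond at the unsubstituted allyl terminus, should give methyl 3-[4-acetoxy-3,5-bis(3-methylbut-2-enyl)phenyl]propanoate F8. Methanolysis of the aryl acetate (K2CO3, MeOH, rt) should then return 4.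

Further compounds
F1 | step 3 | N-methoxy-N-methyl-3-[4-hydroxy-3,5-bis(3-methylbut-2-enyl)phenyl]propanamide | CON(C)C(=O)CCc1cc(CC=C(C)C)c(O)c(CC=C(C)C)c1
F2 | step 3 | 1,3,5-tris(methoxymethoxy)benzene | COCOc1cc(OCOC)cc(OCOC)c1
F3 | step 3 | 2,4,6-tris(methoxymethoxy)phenyllithium | [Li]c1c(OCOC)cc(OCOC)cc1OCOC
F4 | step 3 | 3-[4-hydroxy-3,5-bis(3-methylbut-2-enyl)phenyl]-1-[2,4,6-tris(methoxymethoxy)phenyl]propan-1-one | COCOc1cc(OCOC)c(C(=O)CCc2cc(CC=C(C)C)c(O)c(CC=C(C)C)c2)c(OCOC)c1
F5 | step 2 | 4-hydroxy-6-{4-[4-hydroxy-3,5-bis(3-methylbut-2-enyl)phenyl]-2-oxobutyl}pyran-2-one | O=C1C=C(O)C=C(CC(=O)CCc2cc(CC=C(C)C)c(O)c(CC=C(C)C)c2)O1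
F6 | step 1 | methyl 3-(4-hydroxy-3,5-diiodophenyl)propanoate | COC(=O)CCc1cc(I)c(O)c(I)c1
F7 | step 1 | methyl 3-(4-acetoxy-3,5-diiodophenyl)propanoate | COC(=O)CCc1cc(I)c(OC(C)=O)c(I)c1
F8 | step 1 | methyl 3-[4-acetoxy-3,5-bis(3-methylbut-2-enyl)phenyl]propanoate | COC(=O)CCc1cc(CC=C(C)C)c(OC(C)=O)c(CC=C(C)C)c1
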